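A rate proportional to the free catalyst charged cannot hold here: from the west run to the east run that charge falls by a factor of 1.50, but the late slope of target falls from 1.95 mM min⁻¹ to 0.129 mM min⁻¹, a factor of 15.1.

the same everywhere: impurity 0.46 mM
- west: substrate 0.063 M; partner 0.0693 M; free catalyst 0.63 mM; run made earlier
- east: substrate 0.063 M; partner 0.0693 M; free catalyst 0.42 mM; run made earlier
- south: substrate 0.063 M; partner 0.0693 M; free catalyst 0.95 mM; run made earlier
- south-east: substrate 0.063 M; partner 0.10 M; free catalyst 0.63 mM; run made earlier
- birch: substrate 0.063 M; partner 0.0693 M; free catalyst 0.63 mM; a single well-mixed tank run continuously and read at steady state, 20 min in it on average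
- alder: substrate 0.063 M; partner 0.0693 M (fed, over 20.0 min); free catalyst 0.63 mM; a stirred flask in which partner is dosed at a steady rate over 20.0 min without added volume, worked up at 20 min; time 20 min
- larch: substrate 0.063 M (fed, over 20.0 min); partner 0.0693 M; free catalyst 0.63 mM; a stirred flask in which substrate is dosed at a steady rate over 20.0 min without added volume, worked up at 20 min; time 20 min
- ash: substrate 0.063 M; partner 0.0693 M; free catalyst 0.63 mM; everything together in a closed stirred flask, run for 20 min; time 20 min

| run | time / min | target / % | substrate / % |
|---|---|---|---|
| west | 1.00 | 9.1 | 91.1 |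
| west | 3.00 | 17.5 | 83.8 |
| west | 6.00 | 26.1 | 72.7 |
| west | 8.00 | 35.0 | 67.2 |
| west | 12.0 | 45.4 | 54.9 |
| east | 5.00 | 7.7 | 88.8 |
| east | 10.0 | 9.7 | 90.5 |
| east | 15.0 | 10.0 | 88.5 |
| east | 20.0 | 10.8 | 89.3 |
| east | 25.0 | 11.8 | 89.1 |
| south | 5.00 | 50.5 | 49.0 |
| south | 10.0 | 79.7 | 17.1 |
| south | 15.0 | 98.0 | 2.3 |
| south | 20.0 | 99.3 | 1.9 |
| south | 25.0 | 98.9 | 0 |
| south-east | 5.00 | 23.4 | 74.5 |
| south-east | 10.0 | 41.3 | 57.2 |
| south-east | 15.0 | 58.3 | 40.1 |
| south-east | 20.0 | 72.4 | 24.9 |
| south-east | 25.0 | 86.0 | 12.8 |

(scatter of a reading: 1 percentage point)

- the stated concentrations are those of everything mixed, before any reaction; amounts are the same in each set-up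
- the earlier runs were read with a standard deviation of 1 percentage point
- the feed brings no volume worth counting
- the earlier runs were made in a closed, stirred flask

- the set-up with the highest amount of target at the outlet or at the end, in percent of the substrate put in ("none" if the first two lie within 2 percentage points) (birch / alder / larch / ash / none)
- amount of target at the outlet or at the end, in percent of the substrate put in, birch
- amount of target at the outlet or at the end, in percent of the substrate put in, alder
- amount of target at the outlet or at the end, in percent of the substrate put in, larch
- amount of target at the outlet or at the end, in percent of the substrate put in, ash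

Assume that each impurity removes one free catalyst, as a titrant removes active sites. Define W = 0.170 mM, the working catalyst: free catalyst charged minus impurity charged. In the east run this difference is −0.0400 mM, and its late slope stands far below the west one.

Next read the order. In the south-east run target climbs at 2.20 mM min⁻¹ between 5.00 min and 15.0 min and at 1.75 mM min⁻¹ from there to 25.0 min, while substrate falls from 74.5% to 12.8%. So take the rate as zero order in substrate, rate = nW, with n the turnover frequency.

The west run has the charges of ash, so start ash from the west reading at 12.0 min:

n = 11.5 min⁻¹

target at 20 min = 45.4% + nW(time left)/substrate charge = 70.2%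

The weak link is holding n while partner runs down. Reforge it from the south run, with the same partner charge, where target crosses an overlapping stretch from 50.5% to 79.7%:

n = 7.51 min⁻¹, lower than before

target at 20 min = 61.6%

Commit to that for ash. The forecast reaches 62% for ash by extrapolating the west run, with 50% for birch, 36% for alder, 58% for larch and ash as best, and says: “active catalyst ≈ free catalyst minus impurity”.

The flasks give 57.5% for birch, 48.3% for alder, 49.5% for larch and 66.7% for ash, so ash is best.

    partner + catalyst intermediate B ⇌ catalyst intermediate C (K = 190 M⁻¹, k = 27.6 M⁻¹ s⁻¹)
    substrate + free catalyst → catalyst intermediate A (k = 31.5 M⁻¹ s⁻¹)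
    free catalyst + impurity → spent catalyst (k = 656 M⁻¹ s⁻¹)
    catalyst intermediate C → released group + catalyst intermediate D (k = 2.20 s⁻¹)
    catalyst intermediate D → free catalyst + target (k = 28.7 s⁻¹)
    catalyst intermediate A ⇌ catalyst intermediate B (K = 1.28, k = 0.420 s⁻¹)

In ash, free catalyst has a half-life of 2.3 s by impurity alone at the charged concentrations, far below the 20 min of the run, and at the end impurity stands at 0% of its own charge and spent catalyst at 73.0% of the catalyst charged. The forms still in the round add up to 27.0%, and W over the charge is 27.0%.

Now take the neighbour flask, ash with 0.16 M of substrate. W is unchanged, so zero order predicts the molar target of ash, 42.0 mM, which is 26.3% of its charge. That flask gives 31.2%, with spent catalyst at 73.0%.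

The readings come from a simulation from invented constants; the scatter is artificial.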